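**Retrosynthetic overview**
1. Botryotin E ⇐ acetate opening of a C16 spiro‑epoxide ⇐ C16 ketone plus a sulfur ylide (brings C17).
2. The bicyclo[3.2.1]octene (new rings C and D) ⇐ one operation on a bicyclic enal–vinyl ketone. A deconjugative Michael addition makes C8–C14 and moves the alkene to C9=C11. A transannular aldol then makes C12–C15.
3. Enal–vinyl ketone ⇐ two ozonolyses of the abietane ring C (isopropylidene carbons lost as acetone, then a C13–C14 cut of a silyl dienol ether), followed by acyl Stille vinylation.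
4. Rings A and B with C4, C5 and C10 come unchanged from (−)-abietic acid.
5. Ring order: A and B (chiral pool) → old ring C opened → new rings C and D closed together.

Assumption: commercial (−)-abietic acid (5α‑H, 9α‑H, 10β‑CH3, 4β‑CH3, 4α‑CO2H) carries the C4/C5/C10 configuration of the target. Locants C1–C12 and C18–C20 are those of abietane. From compound 8 on, former C14 is called C15 and former C13 is called C16. The vinyl carbons become C13 and C14, and the ylide carbon becomes C17. TBS = tert‑butyldimethylsilyl.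

Step 1
Reactants: 1 (−)-abietic acid
Product: 2 abietinol (abieta-7,13-dien-18-ol)
Conditions: LiAlH4, THF, reflux; aq. NaOH work-up
Reagents that add atoms: none
Why: LiAlH4 reduction of the hindered C18 acid leaves the diene and C4, C5, C9 and C10 untouched.

Step 2
Reactants: 2 abietinol
Product: 3 8,13-dichloroabietan-18-ol (epimer mixture at C8 and C13)
Conditions: HCl (g, excess), CH2Cl2, 0 °C
Reagents that add atoms: hydrogen chloride, Cl
Why: Markovnikov hydrochlorination (protonation at C7, then at C14) runs through the tertiary C8 and C13 cations and gives the bis‑tertiary dichloride, whose two new centres are erased in step 3.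

Step 3
Reactants: 3 8,13-dichloroabietan-18-ol
Product: 4 abieta-8,13(15)-dien-18-ol
Conditions: Li2CO3, LiBr, DMF, 120 °C
Reagents that add atoms: none
Why: Double Zaitsev dehydrochlorination (E1‑type) removes H9 and H15 to give the two tetrasubstituted non‑conjugated alkenes, the carbonate medium does not equilibrate them to conjugated abietadienes, and the C9 stereocentre is destroyed on purpose.

Step 4
Reactants: 4 abieta-8,13(15)-dien-18-ol
Product: 5 18-hydroxypodocarp-8-en-13-one (β,γ-enone)
Conditions: O3 (1.0 equiv), pyridine, CH2Cl2, −78 °C; Me2S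
Reagents that add atoms: ozone, [O-][O+]=O
Why: Chemoselective ozonolysis cleaves the exposed exocyclic isopropylidene before C8=C9, which is buried next to quaternary C10, and the neutral reductive work-up keeps the enone unconjugated.

Step 5
Reactants: 5 18-hydroxypodocarp-8-en-13-one
Product: 6 13,18-bis(TBSO)podocarpa-8,13-diene
Conditions: TBSOTf (2.4 equiv), Et3N, CH2Cl2, −78 → 0 °C
Reagents that add atoms: tert-butyldimethylsilyl triflate, CC(C)(C)[Si](C)(C)OS(=O)(=O)C(F)(F)F
Why: Soft enolisation removes the doubly activated C14–H (α to the ketone and allylic), so the 8,13-dienol silyl ether forms under kinetic control, and the primary alcohol is silylated in the same operation.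

Step 6
Reactants: 6 13,18-bis(TBSO)podocarpa-8,13-diene
Product: 8 14-oxo-18-(TBSO)-13,14-secopodocarp-8-en-13-oic acid (enal acid), via silyl ester 7 (not isolated)
Conditions: O3, CH2Cl2, −78 °C; Me2S; aqueous work-up (pH 4)
Reagents that add atoms: ozone, [O-][O+]=O
Why: Silyl enol ether ozonolysis cuts only the electron‑rich C13=C14, because C8=C9 then becomes a deactivated tetrasubstituted enal, and the silyl ester hydrolyses on work-up.

Step 7
Reactants: 8 enal acid
Product: 10 enal vinyl ketone (C8–CHO; C8=C9; C9–CH2CH2C(=O)CH=CH2; 18-OTBS), via acid chloride 9 (not isolated)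
Conditions: 1-chloro-N,N,2-trimethylpropenylamine, CH2Cl2, 0 °C; then Bu3SnCH=CH2, Pd(PPh3)4 (5 mol %), THF, 50 °C
Reagents that add atoms: tributyl(vinyl)stannane, C=C[Sn](CCCC)(CCCC)CCCC
Why: Neutral acid chloride formation followed by Stille acylation (zerovalent palladium) tolerates the enal and the silyl ether and touches no stereocentre.

Step 8
Reactants: 10 enal vinyl ketone
Product: 13 tetracyclic 15-OTBS 16-ketone (bicyclo[3.2.1]oct-6-ene; C14 α on C8; C15 bridge β; 15-OTBS over the C9=C11 bridge), via keto aldehyde 11 (not isolated), via ketol 12 (not isolated)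
Conditions: DBU (0.3 equiv), MeCN (0.005 M), 0 °C → rt; then 2,6-lutidine, TBSOTf (1.2 equiv), −20 °C
Reagents that add atoms: tert-butyldimethylsilyl triflate, CC(C)(C)[Si](C)(C)OS(=O)(=O)C(F)(F)F
Why: Proposed new method: reversible γ‑deprotonation at C11 gives the extended enal dienolate with C12 held cis to C8 by strain against C10, its α‑carbon C8 adds to the tethered vinyl ketone from the α face anti to the axial C10 methyl (deconjugative intramolecular Michael addition that sets C8 and moves the alkene to C9=C11), the equilibrated C12 enolate then closes a transannular aldol through a chair in which the aldehyde oxygen lies equatorial and away from the enolate oxygen (sets C15, with C12 fixed by the bridge), and silylation blocks retro‑aldol; the closest known types are bridged Michael–aldol annulation and deconjugative α‑alkylation of extended enolates.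

Step 9
Reactants: 13 tetracyclic 15-OTBS 16-ketone
Product: 14 C16 spiro-epoxide (oxirane CH2 axial toward the C15 bridge; oxirane O equatorial)
Conditions: Me3SI, NaH, DMSO–THF, 0 °C → rt
Reagents that add atoms: trimethylsulfonium iodide, C[S+](C)C.[I-]
Why: Corey–Chaykovsky epoxidation with the irreversible sulfonium ylide attacks axially past only C14–H and C15–H, because the equatorial path is blocked by C11 on the neighbouring bridgehead, which sets C16; Bredt strain at C12 rules out β‑elimination of the silyloxy group.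

Step 10
Reactants: 14 C16 spiro-epoxide
Product: 15 15,18-bis-O-TBS botryotin E
Conditions: CsOAc, AcOH, DMF, 80 °C
Reagents that add atoms: acetic acid, CC(=O)O
Why: Buffered SN2 opening of the epoxide by acetate takes place at the CH2 terminus only, so the C16–O bond and its configuration are kept and the acetate ends up on C17 without any hydroxyl differentiation.

Step 11
Reactants: 15 15,18-bis-O-TBS botryotin E
Product: 16 botryotin E
Conditions: HF·pyridine, pyridine, THF, 0 °C → rt
Reagents that add atoms: none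
Why: Fluoride desilylation frees the C15 and C18 hydroxyls without touching the acetate, the tertiary alcohol or the shielded C9=C11 alkene.

**Compound list**
1 | (−)-abietic acid, abieta-7,13-dien-18-oic acid | CC(C)C1=CC2=CC[C@H]3[C@](C)(C(=O)O)CCC[C@]3(C)[C@H]2CC1 | starting material
2 | abietinol, abieta-7,13-dien-18-ol | CC(C)C1=CC2=CC[C@H]3[C@](C)(CO)CCC[C@]3(C)[C@H]2CC1 | intermediate
3 | 8,13-dichloroabietan-18-ol, epimers at C8 and C13 | CC(C)C1(Cl)CC2(Cl)CC[C@H]3[C@](C)(CO)CCC[C@]3(C)[C@H]2CC1 | intermediate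
4 | abieta-8,13(15)-dien-18-ol | CC(C)=C1CCC2=C(C1)CC[C@H]3[C@](C)(CO)CCC[C@]23C | intermediate
5 | 18-hydroxypodocarp-8-en-13-one | O=C1CCC2=C(C1)CC[C@H]3[C@](C)(CO)CCC[C@]23C | intermediate
6 | 13,18-bis(TBSO)podocarpa-8,13-diene | CC(C)(C)[Si](C)(C)OC=1CCC2=C(C=1)CC[C@H]3[C@](C)(CO[Si](C)(C)C(C)(C)C)CCC[C@]23C | intermediate
7 | TBS ester of enal acid 8 | CC(C)(C)[Si](C)(C)OC(=O)CCC1=C(C=O)CC[C@H]2[C@](C)(CO[Si](C)(C)C(C)(C)C)CCC[C@]12C | intermediate
8 | enal acid, 14-oxo-18-(TBSO)-13,14-secopodocarp-8-en-13-oic acid | OC(=O)CCC1=C(C=O)CC[C@H]2[C@](C)(CO[Si](C)(C)C(C)(C)C)CCC[C@]12C | intermediate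
9 | acid chloride of 8 | ClC(=O)CCC1=C(C=O)CC[C@H]2[C@](C)(CO[Si](C)(C)C(C)(C)C)CCC[C@]12C | intermediate
10 | enal vinyl ketone | C=CC(=O)CCC1=C(C=O)CC[C@H]2[C@](C)(CO[Si](C)(C)C(C)(C)C)CCC[C@]12C | intermediate
11 | cycloheptenone keto aldehyde (C8 quaternary: CHO β, C14 α; C9=C11) | O=C1CC[C@]2(C=O)CC[C@H]3[C@](C)(CO[Si](C)(C)C(C)(C)C)CCC[C@]3(C)C2=CC1 | intermediate
12 | tetracyclic 15-hydroxy 16-ketone | O=C1CC[C@]23CC[C@H]4[C@](C)(CO[Si](C)(C)C(C)(C)C)CCC[C@]4(C)C2=C[C@H]1[C@H]3O | intermediate
13 | tetracyclic 15-OTBS 16-ketone | O=C1CC[C@]23CC[C@H]4[C@](C)(CO[Si](C)(C)C(C)(C)C)CCC[C@]4(C)C2=C[C@H]1[C@H]3O[Si](C)(C)C(C)(C)C | intermediate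
14 | C16 spiro-epoxide | C5O[C@@]51CC[C@]23CC[C@H]4[C@](C)(CO[Si](C)(C)C(C)(C)C)CCC[C@]4(C)C2=C[C@H]1[C@H]3O[Si](C)(C)C(C)(C)C | intermediate
15 | 15,18-bis-O-TBS botryotin E | CC(=O)OC[C@@]1(O)CC[C@]23CC[C@H]4[C@](C)(CO[Si](C)(C)C(C)(C)C)CCC[C@]4(C)C2=C[C@H]1[C@H]3O[Si](C)(C)C(C)(C)C | intermediate
16 | botryotin E | CC(=O)OC[C@@]1(O)CC[C@]23CC[C@H]4[C@](C)(CO)CCC[C@]4(C)C2=C[C@H]1[C@H]3O | target

Total steps: 11. Longest linear sequence: 11.

**Steps most likely to fail**

Step 8 (the ring C and D cascade; the five‑ring aldol may win, or the C15 epimer may form). The fallback sets out from 10 and returns at 13, and it closes the rings one at a time with reversed polarity at C8.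
- DBU (5 mol %) in CH2Cl2 at −40 °C is stopped at the equilibrated five‑membered aldol. This is the trans cyclopentenol F6, with 15‑OH β and the acryloyl group α.
- TBSOTf and 2,6‑lutidine give its silyl ether F7.
- In F7 the C8=C9 alkene is no longer conjugated and is electron rich. Me2AlCl in CH2Cl2 (−78 → −20 °C) makes it attack the activated enone from the α face.
- C11–H is then lost (conjugate ene, cation–olefin type), which gives 13.

Step 3 (regiochemistry of the double elimination). The fallback sets out from 2 and returns at 5, and it removes the isopropyl group at the aromatic level.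
- Pd/C at 240 °C gives dehydroabietinol F1.
- N‑hydroxyphthalimide and O2 in MeCN at 70 °C give the cumene‑type 15-hydroperoxydehydroabietinol F2.
- Catalytic H2SO4 in acetone (Hock cleavage) gives podocarpa-8,11,13-triene-13,18-diol F3.
- MeI and K2CO3 give 13-methoxypodocarpa-8,11,13-trien-18-ol F4.
- Li, NH3 and t‑BuOH (Birch reduction) give 13-methoxypodocarpa-8,12-dien-18-ol F5, in which C8=C9 is fixed.
- Oxalic acid in aqueous THF hydrolyses the enol ether to 5.

Step 9 (facial selectivity at C16). The fallback sets out from 13 and returns at 15.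
- Ph3P=CH2 gives the 16-methylene compound F8.
- OsO4 (cat.) with N‑methylmorpholine N‑oxide gives the 16,17-diol F9.
- The reagent now delivers oxygen instead of carbon from the more open face, so the outcome at C16 is the complement of the ylide result.
- Ac2O and pyridine acetylate only the primary C17 hydroxyl and give 15.

**Further compounds**
F1 | step 3 | dehydroabietinol | CC(C)c1ccc2c(c1)CC[C@H]3[C@](C)(CO)CCC[C@]23C
F2 | step 3 | 15-hydroperoxydehydroabietinol | CC(C)(OO)c1ccc2c(c1)CC[C@H]3[C@](C)(CO)CCC[C@]23C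
F3 | step 3 | podocarpa-8,11,13-triene-13,18-diol | Oc1ccc2c(c1)CC[C@H]3[C@](C)(CO)CCC[C@]23C
F4 | step 3 | 13-methoxypodocarpa-8,11,13-trien-18-ol | COc1ccc2c(c1)CC[C@H]3[C@](C)(CO)CCC[C@]23C
F5 | step 3 | 13-methoxypodocarpa-8,12-dien-18-ol | COC1=CCC2=C(C1)CC[C@H]3[C@](C)(CO)CCC[C@]23C
F6 | step 8 | trans cyclopentenol (15-OH β, 12-acryloyl α, C8=C9) | C=CC(=O)[C@H]1CC2=C([C@@H]1O)CC[C@H]3[C@](C)(CO[Si](C)(C)C(C)(C)C)CCC[C@]23C
F7 | step 8 | TBS ether of F6 | C=CC(=O)[C@H]1CC2=C([C@@H]1O[Si](C)(C)C(C)(C)C)CC[C@H]3[C@](C)(CO[Si](C)(C)C(C)(C)C)CCC[C@]23C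
F8 | step 9 | 16-methylene compound | C=C1CC[C@]23CC[C@H]4[C@](C)(CO[Si](C)(C)C(C)(C)C)CCC[C@]4(C)C2=C[C@H]1[C@H]3O[Si](C)(C)C(C)(C)C
F9 | step 9 | 16,17-diol | OC[C@@]1(O)CC[C@]23CC[C@H]4[C@](C)(CO[Si](C)(C)C(C)(C)C)CCC[C@]4(C)C2=C[C@H]1[C@H]3O[Si](C)(C)C(C)(C)C
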